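The numbers are invented, and the outcome is calculated.

Does any of the listed changes lift Z.J by the required margin, and how much Z.J stands in the flask at the end?

    L ⇌ Z, rate k1*(cs1 - [Z]) while solid is left; crystals form when [Z] > cs1 (cs1 = 0.062 M, k1 = 0.071 s⁻¹)
    Z + J → Z.J (k2 = 0.049 M⁻¹ s⁻¹)
    2 Z → Z2 (k3 = 0.014 M⁻¹ s⁻¹)
    J ⇌ Q (K4 = 1.8, k4 = 8.7 × 10⁻⁴ s⁻¹)
    Z.J ⇌ E (K5 = 15, k5 = 0.0013 s⁻¹)

L 0.098 M; J 0.0882 M; time 1.5 h

- amount of Z.J at 1.5 h, in percent of the L charged
- the change that raises the amount of Z.J at 1.5 h, in percent of the L charged most ("none" if none brings more than 2 percentage points) (south / north-west / south-east / none)
- amount of Z.J at 1.5 h, in percent of the L charged, after south-east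

- a species is counted by the L in it: one Z2 counts as two
- for a step with 2 of a species take k times the square, and two of it per event
- given per volume of solution although it is solid: L
- at the start none of L is in solution
- run time (flask): 1.5 h

- south: doubling the solubility in step 1, all else as stated
- north-west: doubling the amount of J, all else as stated
- south-east: doubling the dissolution coefficient of step 1, all else as stated

You asked for a quick number and suspected that more J is the lever, so let us work in fractions of the L charged and in powers of ten. We take 0.0625, the standing share, the part of the pair Z.J plus E that is still Z.J once step 5 has come to balance; Z.J then lies 1.18 powers of ten below E. By itself, step 5 relaxes with a half-life of 0.139 h, shorter than 1.5 h, and an excess of Z.J left to step 5 for that whole time fades by 3.26 powers of ten. So we need the pair, and then we multiply.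

Step 1 is fast against step 2, so while solid is left we hold Z at saturation, 0.633 of the charge, with J at 0.900. Step 3 takes two Z each time, so the capture share, the selectivity of Z for step 2, starts at 0.713. We let that start value stand for the whole run, which is an assumption and not a result. That gives 4.46%, and 4.46% after south-east, which leaves Z where we held it.

Doubling J lifts the capture share to 0.833, worth 0.75 percentage points, less than the 2 points required. Doubling the solubility puts saturation above the charge of L, so we let Z reach the whole charge at most, and the share then falls to 0.612. So we answer none.

The forecast gives 4.4%, none and 4.5%, and it too leans on step 5: “so it is equilibrated”.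

The flask gives 4.59%, and 4.58% after south-east; the best change is none, with north-west bringing 0.83 points. At 1.50 h in this flask, Z.J is being made at 0.654 of the rate at which it is used up, each step taken net. The standing share of 0.0625 turns this flask's pair of 65.4% into 4.08%. In the flask charged with 0.053 M of J, it turns a pair of 44.0% into 2.75%, where the reading is 3.25%.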